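**Retrosynthetic overview**
- Benzene ring A and the pyran ring are both made in the last operation: a thermally generated acylketene (carrying C5, C6 and the complete side chain) is joined to a 1,1-dimethoxy-3-silyloxy diene (carrying C7, C8, C8a, C4a and the future pyran carbons).
- Loss of methanol aromatises ring A; the ortho-silyloxy benzylic silyl ether then gives an ortho-quinone methide that closes to the 2,2-dimethylchromene by oxa-6π electrocyclisation.
- The acylketene comes from a chiral dioxinone, made by catalytic asymmetric vinylogous Mukaiyama aldol addition of a dioxinone silyl dienolate to benzaldehyde; this sets the S carbinol.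
- The diene comes from 4,4-dimethoxybut-3-en-2-one (acetyl chloride, 1,1-dichloroethene, then methoxide) by aldol addition to 3-methylbut-2-enal and double silylation.
- Ring order: dioxinone (temporary ketene carrier, bought), then ring A and the pyran ring together.

Assumption: the catalyst made from Cu(OTf)2 and (R)-Tol-BINAP is taken to give the (S)-carbinol (Si-face attack on benzaldehyde); if the rotation of 5 shows the opposite sense, the (S)-ligand is used and nothing else changes.

**Step 1**
Reactants: 1 2,2,6-trimethyl-4H-1,3-dioxin-4-one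
Product: 2 trimethyl[(2,2-dimethyl-6-methylidene-6H-1,3-dioxin-4-yl)oxy]silane
Conditions: LiN(iPr)2 (1.1 equiv, commercial solution), THF, −78 °C; Me3SiCl, −78→0 °C; pentane, filtration, distillation
Reagents that add atoms: chlorotrimethylsilane C[Si](C)(C)Cl
Why: γ-deprotonation of the vinylogous ester and O-silylation of the extended enolate is the standard silyl dienol ether formation; no stereocentre is involved.

**Step 2**
Reactants: 2 trimethyl[(2,2-dimethyl-6-methylidene-6H-1,3-dioxin-4-yl)oxy]silane; 3 benzaldehyde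
Product: 5 6-[(2S)-2-hydroxy-2-phenylethyl]-2,2-dimethyl-4H-1,3-dioxin-4-one, via aldol trimethylsilyl ether 4 (not isolated)
Conditions: Cu(OTf)2 (2 mol%), (R)-Tol-BINAP (2.2 mol%), (Bu4N)(Ph3SiF2) (4 mol%), THF, −78 °C; then 1 M aq HCl, THF, 0 °C
Reagents that add atoms: none
Why: catalytic enantioselective vinylogous Mukaiyama aldol addition, in which the chiral bisphosphine-bound metal dienolate attacks one face of benzaldehyde through its γ-carbon and sets the S carbinol, silyl transfer turns the catalyst over and the acid work-up removes the trimethylsilyl group.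

**Step 3**
Reactants: 5 6-[(2S)-2-hydroxy-2-phenylethyl]-2,2-dimethyl-4H-1,3-dioxin-4-one
Product: 6 2,2-dimethyl-6-[(2S)-2-phenyl-2-(triethylsilyloxy)ethyl]-4H-1,3-dioxin-4-one
Conditions: Et3SiCl (1.2 equiv), imidazole (2 equiv), DMF, 0→20 °C
Reagents that add atoms: chlorotriethylsilane CC[Si](Cl)(CC)CC
Why: routine silyl ether protection of a secondary alcohol; the triethylsilyl group stops the hydroxyl from capturing the ketene in step 8, survives 110 °C and falls off in dilute acid, and the stereocentre is untouched.

**Step 4**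
Reactants: 7 acetyl chloride; 8 1,1-dichloroethene
Product: 10 4,4-dichlorobut-3-en-2-one, via 4,4,4-trichlorobutan-2-one 9 (not isolated)
Conditions: AlCl3 (1.05 equiv), CH2Cl2, 0→20 °C; ice water; distillation (loss of HCl)
Reagents that add atoms: none
Why: Lewis-acid-promoted acylation of an alkene (Kondakov-type Friedel–Crafts acylation): the acylium ion adds to the CH2 terminus, chloride caps the dichloro-stabilised cation and E1cB loss of HCl gives the conjugated enone.

**Step 5**
Reactants: 10 4,4-dichlorobut-3-en-2-one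
Product: 11 4,4-dimethoxybut-3-en-2-one
Conditions: NaOMe (2.1 equiv), MeOH, 0→20 °C; distillation
Reagents that add atoms: sodium methoxide C[O-].[Na+]
Why: two successive addition–elimination (nucleophilic vinylic substitution) events at the β-carbon of the enone replace both chlorides by methoxide.

**Step 6**
Reactants: 11 4,4-dimethoxybut-3-en-2-one; 12 3-methylbut-2-enal
Product: 13 racemic 5-hydroxy-1,1-dimethoxy-7-methylocta-1,6-dien-3-one
Conditions: LiN(iPr)2 (1.05 equiv), THF, −78 °C; 12, −78 °C; AcOH (1.1 equiv) in THF at −78 °C, then pH 7 buffer; used crude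
Reagents that add atoms: none
Why: aldol addition of the kinetic methyl-ketone enolate (the only enolisable site) in 1,2-fashion to the enal; the new carbinol centre is racemic and is destroyed in step 8.

**Step 7**
Reactants: 13 racemic 5-hydroxy-1,1-dimethoxy-7-methylocta-1,6-dien-3-one
Product: 14 racemic 1,1-dimethoxy-7-methyl-3,5-bis(trimethylsilyloxy)octa-1,3,6-triene (mixture of 3E and 3Z)
Conditions: Me3SiOTf (2.3 equiv), Et3N (3.5 equiv), Et2O, −78→0 °C; pentane extraction, no acid contact; used at once
Reagents that add atoms: trimethylsilyl trifluoromethanesulfonate C[Si](C)(C)OS(=O)(=O)C(F)(F)F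
Why: O-silylation of the alcohol followed by soft enolisation and silyl enol ether formation gives a Brassard-type push–pull diene without ever forming an alkoxide that could add to the ketene acetal.

**Step 8**
Reactants: 6 2,2-dimethyl-6-[(2S)-2-phenyl-2-(triethylsilyloxy)ethyl]-4H-1,3-dioxin-4-one; 14 racemic 1,1-dimethoxy-7-methyl-3,5-bis(trimethylsilyloxy)octa-1,3,6-triene
Product: 19 (3S)-3-hydroxy-1-(5-hydroxy-7-methoxy-2,2-dimethyl-2H-chromen-6-yl)-3-phenylpropan-1-one, via acylketene 15 (not isolated), via silylated acylphloroglucinol 16 (not isolated), via ortho-quinone methide 17 (not isolated), via chromene triethylsilyl ether 18 (not isolated)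
Conditions: 14 (2 equiv), 4 Å molecular sieves, toluene, 110 °C, 6 added over 1 h, then 1 h; cool; 0.5 M aq HCl, THF, 0→20 °C
Reagents that add atoms: none
Why: Proposed new method: retro-[4+2] loss of acetone from 6 gives acylketene 15, whose ketene carbon is attacked by the nucleophilic C4 terminus of diene 14 (Mukaiyama-type C-acylation, as known for 1,3-bis(silyloxy)dienes with acid chlorides), the 1,3-dicarbonyl carbon then closes onto the dimethoxy-stabilised cation (overall a formal Diels–Alder benzannulation of the kind Brassard-type dienes give with electron-poor 2π partners) and loss of MeOH aromatises to 16; its ortho-silyloxy benzylic allylic silyl ether expels (Me3Si)2O to ortho-quinone methide 17, which closes by oxa-6π electrocyclisation through the non-chelated oxygen (as in chromene syntheses from ortho-hydroxybenzylic allylic alcohols), dilute acid removes the triethylsilyl group, and the protected, non-enolisable S carbinol is carried through unchanged.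

**Compound list**
1 | 2,2,6-trimethyl-4H-1,3-dioxin-4-one | CC1=CC(=O)OC(C)(C)O1 | starting material
2 | trimethyl[(2,2-dimethyl-6-methylidene-6H-1,3-dioxin-4-yl)oxy]silane | C=C1C=C(O[Si](C)(C)C)OC(C)(C)O1 | intermediate
3 | benzaldehyde | O=Cc1ccccc1 | starting material
4 | 2,2-dimethyl-6-[(2S)-2-phenyl-2-(trimethylsilyloxy)ethyl]-4H-1,3-dioxin-4-one | CC1(C)OC(=O)C=C(C[C@H](O[Si](C)(C)C)c2ccccc2)O1 | intermediate
5 | 6-[(2S)-2-hydroxy-2-phenylethyl]-2,2-dimethyl-4H-1,3-dioxin-4-one | CC1(C)OC(=O)C=C(C[C@H](O)c2ccccc2)O1 | intermediate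
6 | 2,2-dimethyl-6-[(2S)-2-phenyl-2-(triethylsilyloxy)ethyl]-4H-1,3-dioxin-4-one | CC1(C)OC(=O)C=C(C[C@H](O[Si](CC)(CC)CC)c2ccccc2)O1 | intermediate
7 | acetyl chloride | CC(=O)Cl | starting material
8 | 1,1-dichloroethene | C=C(Cl)Cl | starting material
9 | 4,4,4-trichlorobutan-2-one | CC(=O)CC(Cl)(Cl)Cl | intermediate
10 | 4,4-dichlorobut-3-en-2-one | CC(=O)C=C(Cl)Cl | intermediate
11 | 4,4-dimethoxybut-3-en-2-one | COC(OC)=CC(C)=O | intermediate
12 | 3-methylbut-2-enal | CC(C)=CC=O | starting material
13 | racemic 5-hydroxy-1,1-dimethoxy-7-methylocta-1,6-dien-3-one | COC(OC)=CC(=O)CC(O)C=C(C)C | intermediate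
14 | racemic 1,1-dimethoxy-7-methyl-3,5-bis(trimethylsilyloxy)octa-1,3,6-triene (3E/3Z mixture) | COC(OC)=CC(O[Si](C)(C)C)=CC(O[Si](C)(C)C)C=C(C)C | intermediate
15 | (5S)-5-phenyl-5-(triethylsilyloxy)pent-1-ene-1,3-dione | O=C=CC(=O)C[C@H](O[Si](CC)(CC)CC)c1ccccc1 | intermediate
16 | (3S)-1-{2-hydroxy-6-methoxy-3-[3-methyl-1-(trimethylsilyloxy)but-2-en-1-yl]-4-(trimethylsilyloxy)phenyl}-3-phenyl-3-(triethylsilyloxy)propan-1-one (side-chain silyloxy centre racemic) | COc1cc(O[Si](C)(C)C)c(C(O[Si](C)(C)C)C=C(C)C)c(O)c1C(=O)C[C@H](O[Si](CC)(CC)CC)c1ccccc1 | intermediate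
17 | 5-hydroxy-3-methoxy-6-(3-methylbut-2-en-1-ylidene)-4-[(3S)-3-phenyl-3-(triethylsilyloxy)propanoyl]cyclohexa-2,4-dien-1-one | COC1=CC(=O)C(=CC=C(C)C)C(O)=C1C(=O)C[C@H](O[Si](CC)(CC)CC)c1ccccc1 | intermediate
18 | (3S)-1-(5-hydroxy-7-methoxy-2,2-dimethyl-2H-chromen-6-yl)-3-phenyl-3-(triethylsilyloxy)propan-1-one | COc1cc2c(c(O)c1C(=O)C[C@H](O[Si](CC)(CC)CC)c1ccccc1)C=CC(C)(C)O2 | intermediate
19 | (3S)-3-hydroxy-1-(5-hydroxy-7-methoxy-2,2-dimethyl-2H-chromen-6-yl)-3-phenylpropan-1-one | COc1cc2c(c(O)c1C(=O)C[C@H](O)c1ccccc1)C=CC(C)(C)O2 | target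

**Step count**
Total: 8 steps. Longest linear sequence: 5 steps (steps 4, 5, 6, 7, 8); the other branch is steps 1, 2, 3 and joins at step 8.

**Steps most likely to fail**

Step 8 is the main risk. The acylketene may react as an oxa-diene with the enol ether or ketene acetal π-bonds of 14 and end as a γ-pyranone. The methanol set free on aromatisation can quench a second ketene, which is why sieves and slow addition are used. Closure of 17 through the chelated oxygen would give the angular 8-acyl isomer, although keeping the hydrogen bond to the ketone favours the wanted isomer.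

The fallback builds the same two bonds by polar chemistry. It sets out from 6 and 13. Heating 6 with methanol in toluene at 110 °C gives the β-keto ester methyl (5S)-3-oxo-5-phenyl-5-(triethylsilyloxy)pentanoate F1. Silylation of 13 with Me3SiCl and imidazole gives 1,1-dimethoxy-7-methyl-5-(trimethylsilyloxy)octa-1,6-dien-3-one F2. With NaH (2.2 equiv) in THF at 0→50 °C the enolate of F1 displaces one methoxide of F2 by addition–elimination to give methyl 3-methoxy-9-methyl-5-oxo-2-[(3S)-3-phenyl-3-(triethylsilyloxy)propanoyl]-7-(trimethylsilyloxy)deca-3,8-dienoate F3. Dieckmann-type closure of the ketone α-carbon onto the ester and aromatisation give (3S)-1-{2,4-dihydroxy-6-methoxy-3-[3-methyl-1-(trimethylsilyloxy)but-2-en-1-yl]phenyl}-3-phenyl-3-(triethylsilyloxy)propan-1-one F4, whose phenoxide expels silanolate. The fallback comes back to the route at 17, which closes to 18 and is desilylated to 19 as before.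

Step 6 is the second risk, together with the handling of its product in step 7. The free δ-hydroxy ketene acetal 13 can cyclise by addition of the hydroxyl to the dimethoxyvinyl carbon or dehydrate, and the doubly activated allylic silyl ether in 14 may not survive isolation or two hours at 110 °C.

The fallback brings in the pyran carbons after ring A is made and sets out from 11. LiN(iPr)2 and Me3SiCl give 1,1-dimethoxy-3-(trimethylsilyloxy)buta-1,3-diene F5. Heating F5 (2 equiv) with 6 in toluene at 110 °C (through 15) gives (3S)-1-[2-hydroxy-6-methoxy-4-(trimethylsilyloxy)phenyl]-3-phenyl-3-(triethylsilyloxy)propan-1-one F6. NaHCO3 in methanol then frees (3S)-1-(2,4-dihydroxy-6-methoxyphenyl)-3-phenyl-3-(triethylsilyloxy)propan-1-one F7. In the same flask 12 and catalytic ethylenediammonium diacetate in toluene at 110 °C condense at the carbon between the two hydroxyls. The fallback comes back to the route at 17, which closes to 18 through the non-chelated oxygen.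

Step 2 is the third risk: the enantiomeric excess or facial sense may fall short, or silyl-transfer turnover may stall.

The fallback sets the stereocentre by ketone reduction and sets out from 1. The dienolate from 1 and LiN(iPr)2 (2 equiv) in THF at −78 °C is acylated with N-methoxy-N-methylbenzamide to give 2,2-dimethyl-6-(2-oxo-2-phenylethyl)-4H-1,3-dioxin-4-one F8. Asymmetric transfer hydrogenation with RuCl[(S,S)-TsDPEN](p-cymene) in HCO2H–Et3N at 20 °C reduces the aryl ketone to the S alcohol. The fallback comes back to the route at 5.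

**Further compounds**
F1 | step 8 | methyl (5S)-3-oxo-5-phenyl-5-(triethylsilyloxy)pentanoate | COC(=O)CC(=O)C[C@H](O[Si](CC)(CC)CC)c1ccccc1
F2 | step 8 | racemic 1,1-dimethoxy-7-methyl-5-(trimethylsilyloxy)octa-1,6-dien-3-one | COC(OC)=CC(=O)CC(O[Si](C)(C)C)C=C(C)C
F3 | step 8 | methyl 3-methoxy-9-methyl-5-oxo-2-[(3S)-3-phenyl-3-(triethylsilyloxy)propanoyl]-7-(trimethylsilyloxy)deca-3,8-dienoate | COC(=O)C(C(=O)C[C@H](O[Si](CC)(CC)CC)c1ccccc1)C(OC)=CC(=O)CC(O[Si](C)(C)C)C=C(C)C
F4 | step 8 | (3S)-1-{2,4-dihydroxy-6-methoxy-3-[3-methyl-1-(trimethylsilyloxy)but-2-en-1-yl]phenyl}-3-phenyl-3-(triethylsilyloxy)propan-1-one | COc1cc(O)c(C(O[Si](C)(C)C)C=C(C)C)c(O)c1C(=O)C[C@H](O[Si](CC)(CC)CC)c1ccccc1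
F5 | step 6 | 1,1-dimethoxy-3-(trimethylsilyloxy)buta-1,3-diene | COC(OC)=CC(=C)O[Si](C)(C)C
F6 | step 6 | (3S)-1-[2-hydroxy-6-methoxy-4-(trimethylsilyloxy)phenyl]-3-phenyl-3-(triethylsilyloxy)propan-1-one | COc1cc(O[Si](C)(C)C)cc(O)c1C(=O)C[C@H](O[Si](CC)(CC)CC)c1ccccc1
F7 | step 6 | (3S)-1-(2,4-dihydroxy-6-methoxyphenyl)-3-phenyl-3-(triethylsilyloxy)propan-1-one | COc1cc(O)cc(O)c1C(=O)C[C@H](O[Si](CC)(CC)CC)c1ccccc1
F8 | step 2 | 2,2-dimethyl-6-(2-oxo-2-phenylethyl)-4H-1,3-dioxin-4-one | CC1(C)OC(=O)C=C(CC(=O)c2ccccc2)O1
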